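**Plan**

Labdane numbering is used: C6 acetoxy carbon, C7 ketone, C8 methylated cyclobutane carbon, C9 central quaternary carbon, C10 angular carbon, C13 carbinol, C14 cyclobutane CH, C15 cyclobutane CH2.
Retrosynthesis: the 6β-acetoxy-7-ketone is traced back to a C6=C7 enol acetate; the C13–C14 bond is cut to a C13 methyl ketone and a C14 methylene; C9–C14 and C8–C15 are cut to a ring B enone and ethylene; the enone is traced to sclareol.
Forward: rings A and B come from sclareol (C14/C15 excised, dehydration, allylic oxidation); the cyclobutane arises by enone–ethylene photocycloaddition; the cyclopentane is closed last by Norrish–Yang cyclisation; the C6 acetate is set at the end by an enol ester epoxide rearrangement.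
Enabling feature: the C13 carbonyl of the 3-oxobutyl chain has no gamma hydrogen (C9 is quaternary) and its only delta hydrogens sit on cyclobutane carbon C14 (C8 and C10 are quaternary), so 1,6-hydrogen transfer and closure can only build the ring C9–C11–C12–C13–C14.
Stereochemistry: C5 and C10 come from sclareol; C8 and C9 from α-face cycloaddition anti to the C10 methyl; C14 from the obligatory cis fusion; C13 from the face of ketyl closure; C6 from α-face epoxidation and an acetoxy shift with inversion.

Key step: step 8

Remark: the two carbons from ethylene are numbered C15 (on C8) and C14 (on C9); the C7 carbonyl is carried through the irradiation as its C6=C7 enol acetate, which is transparent near 300 nm and later supplies the C6 acetate.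

**Route**

Step 1
Reactants: 1 sclareol, (13R)-labd-14-ene-8α,13-diol
Product: 4 8α-hydroxy-14,15-dinorlabdan-13-one, via labdane-8α,13,14,15-tetrol 2 (not isolated), via 8α,13-dihydroxy-15-norlabdan-14-al 3 (not isolated)
Conditions: OsO4 (cat.), NaIO4, THF/H2O, 45 °C
Reagents that add atoms: none
Why: Lemieux–Johnson oxidation, in which OsO4 dihydroxylates the only alkene and NaIO4 cleaves first the C14–C15 glycol and then the α-hydroxy aldehyde, so that C15 and C14 leave and C13 remains as the methyl ketone with no stereocentre touched.

Step 2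
Reactants: 4 8α-hydroxy-14,15-dinorlabdan-13-one
Product: 5 14,15-dinorlabd-8-en-13-one
Conditions: PPh3, I2, CH2Cl2, 25 °C
Reagents that add atoms: none
Why: Dehydration of a tertiary alcohol with PPh3/I2, in which the C8 hydroxyl leaves as an oxyphosphonium group (E1) and the HI released should equilibrate the alkene isomers to the tetrasubstituted C8=C9 olefin, while capture of the C8 cation by the chain carbonyl as a cyclic enol ether is reversible under the same acid.

Step 3
Reactants: 5 14,15-dinorlabd-8-en-13-one
Product: 6 14,15-dinorlabd-8-ene-7,13-dione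
Conditions: Na2CrO4, NaOAc, Ac2O, AcOH, 40 °C
Reagents that add atoms: sodium chromate Na2CrO4, [Na+].[Na+].[O-][Cr](=O)(=O)[O-]
Why: Chromate allylic oxidation, which in labd-8-enes attacks the ring allylic methylene C7 in preference to the side-chain C11 methylene and the C17 methyl and should give the conjugated 8-en-7-one without touching the saturated methyl ketone.

Step 4
Reactants: 6 14,15-dinorlabd-8-ene-7,13-dione
Product: 7 13,13-(ethylenedioxy)-14,15-dinorlabd-8-en-7-one
Conditions: HOCH2CH2OH, PPTS, benzene, reflux (Dean–Stark)
Reagents that add atoms: ethylene glycol, OCCO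
Why: Acid-catalysed acetalisation with water removal should be chemoselective for the unhindered saturated C13 ketone, because the conjugated, tetrasubstituted C7 enone carbonyl next to quaternary centres acetalises far more slowly.

Step 5
Reactants: 7 13,13-(ethylenedioxy)-14,15-dinorlabd-8-en-7-one; 8 ethylene
Product: 9 8α,9α-ethano-13,13-(ethylenedioxy)-14,15-dinorlabdan-7-one
Conditions: hν (λ > 340 nm, uranium-glass filter), C2H4-saturated CH2Cl2, −78 °C
Reagents that add atoms: none
Why: Enone–alkene [2+2] photocycloaddition through the enone triplet and a 1,4-biradical, in which ethylene should add to the α face of C8=C9, anti to the axial C10 methyl that shields the β face, and close to the cis-fused cyclobutane, setting C8 (methyl β) and C9 (chain β) together.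

Step 6
Reactants: 9 8α,9α-ethano-13,13-(ethylenedioxy)-14,15-dinorlabdan-7-one
Product: 11 7-acetoxy-8α,9α-ethano-13,13-(ethylenedioxy)-14,15-dinorlabd-6-ene, via potassium C6 enolate 10 (not isolated)
Conditions: KN(SiMe3)2, THF, −78 → 0 °C; Ac2O, −78 → 25 °C
Reagents that add atoms: acetic anhydride, CC(=O)OC(C)=O
Why: Enol ester formation by O-acylation of a potassium enolate, which is regiochemically unambiguous because C8 is quaternary and the C7 ketone can be deprotonated only at C6.

Step 7
Reactants: 11 7-acetoxy-8α,9α-ethano-13,13-(ethylenedioxy)-14,15-dinorlabd-6-ene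
Product: 12 7-acetoxy-8α,9α-ethano-14,15-dinorlabd-6-en-13-one
Conditions: PPTS, acetone/H2O 9:1, 50 °C
Reagents that add atoms: water, O
Why: Acetal hydrolysis through the oxocarbenium ion frees the methyl ketone, whereas the enol acetate can hydrolyse only by the much slower acid-catalysed ester pathway and should survive.

Step 8
Reactants: 12 7-acetoxy-8α,9α-ethano-14,15-dinorlabd-6-en-13-one
Product: 13 (13S)-7-acetoxy-13-hydroxy-8α,15:9α,14-dicyclolabd-6-ene
Conditions: hν (300 nm, Pyrex), degassed t-BuOH/benzene 4:1, 0.003 M, 25 °C
Reagents that add atoms: none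
Why: Norrish–Yang photocyclisation: n,π* excitation of the C13 ketone, the only chromophore at 300 nm, is followed by 1,6-hydrogen transfer from C14 through a seven-membered transition state and by recombination of the 1,5-biradical (C13 ketyl, C14 cyclobutyl radical) to the C13–C14 bond. The closest known reaction type is δ-hydrogen abstraction with cyclopentanol formation in ketones that lack γ hydrogens; here γ-hydrogen cleavage is excluded because C9 is quaternary, and C14 is the only δ carbon bearing hydrogen because C8 and C10 are quaternary. The cyclopentane C9–C11–C12–C13–C14 closes by radical–radical coupling, and because both termini hang on C9 it can only be cis-fused to the cyclobutane, which fixes C14 with H14 on the ring B side. C13 is controlled only by which face of the ketyl closes: in the hydrogen-bonding medium the solvated hydroxyl should take the open exo side anti to C15 and leave the methyl syn to C15 as required, and this is the least secured selectivity. Site selectivity rests on the absence of other δ hydrogens and on the preference for the seven-membered over the eight-membered transition states to C15, C17, C20 and C1, and the alcohol solvent should also slow hydrogen back-transfer in the biradical. The C7 carbonyl stays silent as its enol acetate, which does not absorb at 300 nm and is kept away from the chain carbonyl by the substituents on C8.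

Step 9
Reactants: 13 (13S)-7-acetoxy-13-hydroxy-8α,15:9α,14-dicyclolabd-6-ene
Product: 15 (13S)-6β-acetoxy-13-hydroxy-8α,15:9α,14-dicyclolabdan-7-one, via 6α,7α-epoxy-7β-acetate 14 (not isolated)
Conditions: DMDO, acetone, 0 °C; evaporate; toluene, 110 °C (base-washed glass)
Reagents that add atoms: dimethyldioxirane, CC1(C)OO1
Why: Enol ester epoxidation followed by thermal enol ester epoxide rearrangement, in which DMDO should attack C6=C7 from the α face away from the β methyls on C4, C10 and C8, and on heating without acid the acetoxy group shifts from C7 to C6 across the β face with inversion at C6 while the epoxide oxygen becomes the C7 carbonyl, which sets the 6β-acetate.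

**Compound list**

1 | sclareol, (13R)-labd-14-ene-8α,13-diol | C=C[C@](C)(O)CC[C@H]1[C@](C)(O)CC[C@H]2C(C)(C)CCC[C@]12C | starting material
2 | (13R)-labdane-8α,13,14,15-tetrol (both C14 epimers) | OCC(O)[C@](C)(O)CC[C@H]1[C@](C)(O)CC[C@H]2C(C)(C)CCC[C@]12C | intermediate
3 | (13R)-8α,13-dihydroxy-15-norlabdan-14-al | O=C[C@](C)(O)CC[C@H]1[C@](C)(O)CC[C@H]2C(C)(C)CCC[C@]12C | intermediate
4 | 8α-hydroxy-14,15-dinorlabdan-13-one | CC(=O)CC[C@H]1[C@](C)(O)CC[C@H]2C(C)(C)CCC[C@]12C | intermediate
5 | 14,15-dinorlabd-8-en-13-one | CC(=O)CCC1=C(C)CC[C@H]2C(C)(C)CCC[C@]12C | intermediate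
6 | 14,15-dinorlabd-8-ene-7,13-dione | CC(=O)CCC1=C(C)C(=O)C[C@H]2C(C)(C)CCC[C@]12C | intermediate
7 | 13,13-(ethylenedioxy)-14,15-dinorlabd-8-en-7-one | CC1(CCC2=C(C)C(=O)C[C@H]3C(C)(C)CCC[C@]23C)OCCO1 | intermediate
8 | ethylene | C=C | starting material
9 | 8α,9α-ethano-13,13-(ethylenedioxy)-14,15-dinorlabdan-7-one (cyclobutane C8–C15–C14–C9 on the α face, cis-fused; C17 methyl and C11 chain β) | C1C(=O)[C@@]2(C)CC[C@@]2(CCC3(C)OCCO3)[C@@]2(C)CCCC(C)(C)[C@H]12 | intermediate
10 | potassium C6=C7 enolate of 9 | C1=C([O-])[C@@]2(C)CC[C@@]2(CCC3(C)OCCO3)[C@@]2(C)CCCC(C)(C)[C@H]12.[K+] | intermediate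
11 | 7-acetoxy-8α,9α-ethano-13,13-(ethylenedioxy)-14,15-dinorlabd-6-ene (C6=C7 enol acetate) | C1=C(OC(C)=O)[C@@]2(C)CC[C@@]2(CCC3(C)OCCO3)[C@@]2(C)CCCC(C)(C)[C@H]12 | intermediate
12 | 7-acetoxy-8α,9α-ethano-14,15-dinorlabd-6-en-13-one (3-oxobutyl chain on C9) | C1=C(OC(C)=O)[C@@]2(C)CC[C@@]2(CCC(C)=O)[C@@]2(C)CCCC(C)(C)[C@H]12 | intermediate
13 | (13S)-7-acetoxy-13-hydroxy-8α,15:9α,14-dicyclolabd-6-ene (C13–C14 bond closed; H14 on the ring B side; 13-OH anti and C16 methyl syn to C15) | C1=C(OC(C)=O)[C@@]2(C)C[C@H]3[C@@]2(CC[C@]3(C)O)[C@@]2(C)CCCC(C)(C)[C@H]12 | intermediate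
14 | (13S)-7β-acetoxy-6α,7α-epoxy-13-hydroxy-8α,15:9α,14-dicyclolabdane | O1[C@H]2[C@]1(OC(C)=O)[C@@]3(C)C[C@H]4[C@@]3(CC[C@]4(C)O)[C@@]3(C)CCCC(C)(C)[C@H]23 | intermediate
15 | (13S)-6β-acetoxy-13-hydroxy-8α,15:9α,14-dicyclolabdan-7-one (CNP0330581.1) | CC(=O)O[C@@H]1C(=O)[C@@]2(C)C[C@H]3[C@@]2(CC[C@]3(C)O)[C@@]2(C)CCCC(C)(C)[C@H]12 | target

**Step count and risks**

Total step count: 9. Longest linear sequence: 9 steps, from sclareol.

Step 8. The 1,5-biradical may close on the other face of the C13 ketyl, so that the C13 epimer predominates; slow hydrogen transfer from the cyclobutane C–H would only lengthen the irradiation. The fallback sets out from 12 and comes back at 15, and sets C13 by radical hydration instead of in the photocyclisation. Irradiation as in step 8 would give the C13-epimeric carbinol F1, and the conditions of step 9 should convert it into the C13 epimer of the target F2. Burgess reagent (benzene, 60 °C) should dehydrate F2 by syn elimination to the C12=C13 olefin F3 together with its exocyclic C13=C16 isomer F4. Mukaiyama hydration of this olefin mixture (Mn(dpm)3 cat., PhSiH3, O2, i-PrOH, 0 °C; then PPh3) generates the same tertiary C13 radical from both olefins. O2 should trap that radical on the open exo face anti to C15, which gives 15.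

Step 9. Traces of acid may open the epoxy acetate with retention, or the epoxidation may take the β face; either would place the acetate on the α side of C6. The fallback sets out from 13 and comes back at 15. NBS in THF/H2O at 0 °C should brominate the enol acetate from the α face to the 6α-bromo-7-ketone F5. CsOAc with 18-crown-6 in toluene at 60 °C should then displace the α-keto bromide by SN2 with inversion to the 6β-acetate 15.

Step 5. The cycloaddition may give a trans ring fusion, which cannot be corrected by epimerisation because C8 is quaternary, or may show poor face selectivity. The fallback sets out from 7 and comes back at 9. Photocycloaddition with acetylene (hν, λ > 340 nm, acetone, −78 °C) should give the cyclobutene F6, whose ring fusion can only be cis. Hydrogenation (H2, Pd/C, EtOAc, 25 °C) then gives 9.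

Further compounds
F1 | step 8 | (13R)-7-acetoxy-13-hydroxy-8α,15:9α,14-dicyclolabd-6-ene (C13 epimer of 13) | C1=C(OC(C)=O)[C@@]2(C)C[C@H]3[C@@]2(CC[C@@]3(C)O)[C@@]2(C)CCCC(C)(C)[C@H]12
F2 | step 8 | (13R)-6β-acetoxy-13-hydroxy-8α,15:9α,14-dicyclolabdan-7-one (C13 epimer of 15) | CC(=O)O[C@@H]1C(=O)[C@@]2(C)C[C@H]3[C@@]2(CC[C@@]3(C)O)[C@@]2(C)CCCC(C)(C)[C@H]12
F3 | step 8 | 6β-acetoxy-8α,15:9α,14-dicyclolabd-12-en-7-one | CC(=O)O[C@@H]1C(=O)[C@@]2(C)C[C@H]3[C@@]2(CC=C3C)[C@@]2(C)CCCC(C)(C)[C@H]12
F4 | step 8 | 6β-acetoxy-8α,15:9α,14-dicyclolabd-13(16)-en-7-one | CC(=O)O[C@@H]1C(=O)[C@@]2(C)C[C@H]3[C@@]2(CCC3=C)[C@@]2(C)CCCC(C)(C)[C@H]12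
F5 | step 9 | (13S)-6α-bromo-13-hydroxy-8α,15:9α,14-dicyclolabdan-7-one | Br[C@H]1C(=O)[C@@]2(C)C[C@H]3[C@@]2(CC[C@]3(C)O)[C@@]2(C)CCCC(C)(C)[C@H]12
F6 | step 5 | 8α,9α-etheno-13,13-(ethylenedioxy)-14,15-dinorlabdan-7-one (cis-fused cyclobutene) | C1C(=O)[C@@]2(C)C=C[C@@]2(CCC3(C)OCCO3)[C@@]2(C)CCCC(C)(C)[C@H]12
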